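## The problem

The target, 6-[2-hydroxy-6-(hydroxymethyl)-4-methylphenoxy]-3-[(1S)-1-hydroxy-3-methylbutyl]-2-methoxybenzoic acid, is a diaryl ether of two densely substituted benzene rings. Ring A is numbered C1 (CO2H), C2 (OMe), C3 (side chain), C4 and C5 (both CH) and C6 (aryloxy). Ring B is numbered C1' (ether oxygen), C2' (OH), C4' (CH3) and C6' (CH2OH). The ether oxygen lies between CO2H on ring A and both OH and CH2OH on ring B, so any late aryl–O coupling on intact rings would have to join two hindered, electron-rich partners. Ring A carries four contiguous substituents (C6, C1, C2, C3) whose relative positions must be fixed without reliance on directing-group selectivity. The only stereocenter is the (S)-configured benzylic carbinol of the side chain (O > aryl > CH2 > H). No second stereocenter exists to relay control, so it must be set by a reagent and then carried through unchanged. Both benzylic C–O bonds are at risk: the secondary one, on an ortho-methoxy arene, can ionise in acid, and both can be hydrogenolysed. Ring B is a catechol monoether and oxidises easily, and the acid at C1 is flanked on both sides, so an ordinary alkyl ester there would be hard to saponify. The enabling feature is the C4–C5 CH=CH unit beside the C6/C1/C2/C3 array. It maps onto a 4-aryloxy-3-alkoxycarbonyl-2-pyrone (C1, C6, C5, C4) plus a two-carbon alkoxyalkyne (C2, C3), so ring A can be closed as an arene with every substituent already in place.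

## Retrosynthesis

Target 23 is traced back to acid 22 by removing the two silyl ethers, and 22 to benzyl ester 21 by removing two benzyl groups. A benzyl ester is preferred to a methyl ester because the flanked C1 carboxyl then appears by hydrogenolysis, together with the C2' phenol, and no hindered saponification is needed. The two benzylic alcohols stay silylated during that hydrogenolysis so that their C–O bonds are not reduced. The forward steps ask only for neutral hydrogenolysis and a fluoride treatment.

In 21, ring A is opened at C1–C2 and C3–C4, and one CO2 is added back across C1 and C4. This gives pyrone 12 and the (S)-silyloxy methyl ynol ether 19, connected through the bicyclic lactone 20. The neighbouring options are a cut of the diaryl ether on an intact ring A, or a ring A cut that leaves a phenol to be methylated later. The chosen cut beats both because the OMe arrives already on carbon, the aryl–O bond is already present, and the arene forms without an oxidation step. The precursors are a monocyclic lactone and an acyclic alkyne. The forward reaction must deliver one regiochemistry: the alkyne carbon carrying the chain bonds to pyrone C6.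

Pyrone 12 is cut at the C4–O(aryl) bond into 4-chloropyrone 11 and phenol 6. This moves the hindered ether formation onto a vinylogous acid chloride, where addition–elimination tolerates a doubly ortho-substituted phenoxide far better than a copper- or palladium-mediated coupling of two arenes. The forward step needs attack at C4 rather than at C6 or the lactone carbonyl.

Chloride 11 comes from hydroxypyrone 10. Pyrone 10 is opened at the O1–C6 bond to acylmalonate 9, which is cut at the C3–C4 bond into dibenzyl malonate 7 and (E)-3-ethoxyacryloyl chloride 8, both commercial. The malonate supplies C2, C3 and the ester; the acryloyl unit supplies C4 to C6 at the correct oxidation level. The forward steps are a malonate C-acylation and an acid-induced lactonisation with loss of one benzyl group.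

Phenol 6 is traced through diol 5 and aldehyde 4 (loss of silyl, then oxidation level), then to catechol 3 (loss of benzyl), then to 2 (O-methyl) and to creosol 1 (C–CHO bond at the only free position ortho to OH). Benzyl is chosen for the C2' oxygen because it does not migrate between adjacent oxygens under the basic coupling conditions, whereas a silyl group would. The forward steps ask for one regioselective O-benzylation and one chemoselective O-silylation.

Alkyne 19 is traced to alcohol 18 (loss of silyl), to ynone 17 (the stereocenter is erased, to be reset by catalyst control), to racemic alcohol 16 and finally to the C2–C3 bond between lithium methoxyacetylide 15 and isovaleraldehyde 14. Acetylide 15 is made in the flask from chloroacetaldehyde dimethyl acetal 13. The forward steps must stay neutral or basic throughout, since the ynol ether hydrates and rearranges in acid.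

## Roads not taken

Alternative 1: Ring B would be built last by cutting C4'–C5' and C1'–C6'. The kinetic lithium enolate of 1,1-dimethoxypropan-2-one A3 would add in a conjugate sense to the ring A aryloxymethyl propynyl ketone A2. The ArO–CH carbanion would then close on the new ketone, and dehydration would give the phenol A1 with C6' as a dimethyl acetal.
- Merits: the ether oxygen is attached as a simple alkyl aryl ether before ring B exists, so no hindered diaryl ether has to be made. The C2' phenol appears unprotected, so no benzyl group and no hydrogenolysis near the benzylic alcohols are needed. On this point it is better than the chosen plan, which answers by keeping both benzylic oxygens silylated while the benzyl groups are removed.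
- Weak points: A2 already contains the complete ring A with its four contiguous substituents and the stereocenter, so the harder ring is left unsolved. The annulation needs a ketone enolate to add 1,4 and not 1,2 to an ynone, in the presence of a second acidic site (the ArOCH2 ketone) and a free or masked carboxyl. The acetal must afterwards be hydrolysed and reduced.
- Comparison: the chosen route builds the difficult ring in its key step and buys ring B from creosol in five routine steps.

Alternative 2: Ring A would be cut at C1–C2 and C5–C6. The 1-methoxy-1-silyloxy diene A5, carrying the side chain, would add to the aryloxypropiolate A6, and loss of methanol would give the 2-hydroxybenzoate A4.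
- Merits: normal-demand cycloadditions of vinylketene acetals with propiolates are a broad and reliable family, arguably better documented than the pyrone–ynol ether pairing. Against this the chosen plan sets the irreversible loss of CO2 and partners that are stable, isolable compounds.
- Weak points: A6 is a push-pull alkyne, since the aryloxy group donates into the propiolate, so it is a weak dienophile, and it must itself be made from the hindered phenol. A5 must be generated from an ester whose enolate has a beta-silyloxy leaving group, so elimination threatens the stereocenter-bearing carbon. A4 still needs O-methylation of a hydrogen-bonded phenol flanked on both sides, which adds a step.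
- Comparison: both plans close ring A by a [4+2] reaction, but only the chosen one delivers the C2 methoxy group directly.

Alternative 3: No ring would be formed. Fluoride would release the C1–C6 aryne from the silylaryl triflate A8, the phenoxide of 6 would add at C6, and the C1 aryl anion would be trapped by CO2 to give acid A7.
- Merits: it is the most convergent option. The regiochemistry of addition to a 3-methoxyaryne is dependable, and the free acid appears directly with no ester to remove. If it worked it would be shorter than the chosen endgame.
- Weak points: A8 is itself a benzene with four contiguous substituents, so the substitution problem of ring A is moved into a fragment rather than solved. The three-component capture needs a doubly ortho-substituted phenoxide to outrun protonation of the aryl anion by adventitious proton sources. CO2 can also bind the phenoxide reversibly before it meets the aryne.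
- Comparison: the chosen plan gives up some convergence but creates the contiguous pattern of ring A in the key step from a malonate and a four-step alkyne.

Key step: step 14

Assumption: dibenzyl malonate 7 and (E)-3-ethoxyacryloyl chloride 8 are taken as commercial; the stereodescriptor of the target is (S) as derived from the drawn structure.

Step 1
Reactants: 1 creosol (2-methoxy-4-methylphenol)
Product: 2 2-hydroxy-3-methoxy-5-methylbenzaldehyde
Conditions: MgCl2, Et3N, (CH2O)n, MeCN, reflux; aq. HCl
Reagents that add atoms: paraformaldehyde (as formaldehyde), C=O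
Why: Casnati–Skattebøl ortho-formylation; the magnesium phenoxide delivers formaldehyde to the only free position ortho to OH, and a second formaldehyde accepts hydride to give the aldehyde.

Step 2
Reactants: 2 2-hydroxy-3-methoxy-5-methylbenzaldehyde
Product: 3 2,3-dihydroxy-5-methylbenzaldehyde
Conditions: BBr3, CH2Cl2, −78 °C to rt; H2O
Reagents that add atoms: none
Why: Lewis acid cleavage of an aryl methyl ether, routine for ortho-vanillin-type aldehydes; the formyl group survives at low temperature.

Step 3
Reactants: 3 2,3-dihydroxy-5-methylbenzaldehyde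
Product: 4 3-(benzyloxy)-2-hydroxy-5-methylbenzaldehyde
Conditions: NaH (2.1 equiv), DMSO, rt; BnBr (1.0 equiv); aq. HCl
Reagents that add atoms: benzyl bromide, BrCc1ccccc1
Why: Regioselective Williamson mono-alkylation of a catecholate dianion; the 2-oxide is conjugated with and chelated to the formyl group, so the 3-oxide is the stronger nucleophile and takes the single equivalent of BnBr.

Step 4
Reactants: 4 3-(benzyloxy)-2-hydroxy-5-methylbenzaldehyde
Product: 5 2-(benzyloxy)-6-(hydroxymethyl)-4-methylphenol
Conditions: NaBH4, MeOH/THF, 0 °C
Reagents that add atoms: none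
Why: Borohydride reduction of an aryl aldehyde; the benzyl ether and phenol are inert.

Step 5
Reactants: 5 2-(benzyloxy)-6-(hydroxymethyl)-4-methylphenol
Product: 6 2-(benzyloxy)-4-methyl-6-{[(triisopropylsilyl)oxy]methyl}phenol
Conditions: TIPSCl (1.05 equiv), imidazole, CH2Cl2, 0 °C
Reagents that add atoms: triisopropylsilyl chloride, CC(C)[Si](Cl)(C(C)C)C(C)C
Why: Chemoselective silylation as known for salicyl alcohols; the primary benzylic hydroxyl is more nucleophilic toward the bulky silyl chloride than the neutral phenol, which sits between two ortho substituents.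

Step 6
Reactants: 7 dibenzyl malonate; 8 (E)-3-ethoxyacryloyl chloride
Product: 9 dibenzyl 2-[(2E)-3-ethoxyprop-2-enoyl]propanedioate
Conditions: MgCl2, Et3N, MeCN, 0 °C to rt; aq. HCl
Reagents that add atoms: none
Why: Magnesium-mediated C-acylation of a malonate by an acid chloride (Rathke conditions); the magnesium chelate of the product, which is fully enolised, prevents O-acylation and a second acylation.

Step 7
Reactants: 9 dibenzyl 2-[(2E)-3-ethoxyprop-2-enoyl]propanedioate
Product: 10 benzyl 4-hydroxy-2-oxo-2H-pyran-3-carboxylate
Conditions: HCO2H, 70 °C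
Reagents that add atoms: none
Why: Acid-promoted lactonisation by oxa-conjugate addition–elimination; one ester carbonyl oxygen adds to the ethoxy-bearing terminus, ethanol leaves, and formic acid debenzylates the 2-benzyloxypyrylium ion, the same closure that converts dialkyl (3-alkoxyallylidene)malonates into 3-alkoxycarbonyl-2-pyrones.

Step 8
Reactants: 10 benzyl 4-hydroxy-2-oxo-2H-pyran-3-carboxylate
Product: 11 benzyl 4-chloro-2-oxo-2H-pyran-3-carboxylate
Conditions: (COCl)2, DMF (cat.), CH2Cl2, 0 °C to rt
Reagents that add atoms: oxalyl chloride, O=C(Cl)C(Cl)=O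
Why: Vilsmeier-type conversion of a vinylogous acid into its vinylogous acid chloride, as practised on 4-hydroxycoumarins, 4-hydroxy-2-pyrones and tetronic acids.

Step 9
Reactants: 6 2-(benzyloxy)-4-methyl-6-{[(triisopropylsilyl)oxy]methyl}phenol; 11 benzyl 4-chloro-2-oxo-2H-pyran-3-carboxylate
Product: 12 benzyl 4-[2-(benzyloxy)-4-methyl-6-{[(triisopropylsilyl)oxy]methyl}phenoxy]-2-oxo-2H-pyran-3-carboxylate
Conditions: K2CO3, MeCN, 0 °C to rt
Reagents that add atoms: none
Why: Addition–elimination (vinylogous acyl substitution) of a phenoxide at C4 of a 4-chloro-2-pyrone, known for 4-chloropyrones and 4-chlorocoumarins; C4 is activated by both the lactone carbonyl and the ester, and the silyl group stays on the alkyl oxygen because the phenoxide is the more stable anion.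

Step 10
Reactants: 13 chloroacetaldehyde dimethyl acetal (2-chloro-1,1-dimethoxyethane); 14 isovaleraldehyde (3-methylbutanal)
Product: 16 rac-1-methoxy-5-methylhex-1-yn-3-ol, via lithium methoxyacetylide 15 (not isolated)
Conditions: LiNEt2 (3 equiv, from Et2NH and n-BuLi), THF, 0 °C; then 14, −78 to 0 °C; aq. NH4Cl
Reagents that add atoms: none
Why: Two eliminations (methanol, then HCl) and a deprotonation convert the chloroacetal into the lithium alkoxyacetylide in the flask, which adds 1,2 to the aldehyde; the product is racemic and is kept away from acid.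

Step 11
Reactants: 16 rac-1-methoxy-5-methylhex-1-yn-3-ol
Product: 17 1-methoxy-5-methylhex-1-yn-3-one
Conditions: MnO2 (activated, excess), CH2Cl2, rt
Reagents that add atoms: none
Why: Oxidation of a propargylic alcohol by manganese dioxide under neutral, anhydrous conditions, which the acid-labile ynol ether tolerates.

Step 12
Reactants: 17 1-methoxy-5-methylhex-1-yn-3-one
Product: 18 (S)-1-methoxy-5-methylhex-1-yn-3-ol
Conditions: Ru[(S,S)-TsNCH(Ph)CH(Ph)NH](p-cymene) (1 mol %), i-PrOH, rt
Reagents that add atoms: none
Why: Noyori–Ikariya asymmetric transfer hydrogenation of an alkynyl ketone; the (S,S) catalyst places the alkynyl group where an aryl group sits in aryl ketone reductions and so delivers hydride to the face that gives the (S) alcohol, and the base-free amido complex keeps the medium neutral for the alkoxy-ynone.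

Step 13
Reactants: 18 (S)-1-methoxy-5-methylhex-1-yn-3-ol
Product: 19 (S)-tert-butyl[(1-methoxy-5-methylhex-1-yn-3-yl)oxy]dimethylsilane
Conditions: TBSCl, imidazole, DMF, 0 °C to rt
Reagents that add atoms: tert-butyldimethylsilyl chloride, CC(C)(C)[Si](C)(C)Cl
Why: Standard silylation of a secondary alcohol under buffered, non-acidic conditions; the tert-butyldimethylsilyl group is chosen over a bulkier one to keep the reacting alkyne carbon accessible.

Step 14
Reactants: 12 benzyl 4-[2-(benzyloxy)-4-methyl-6-{[(triisopropylsilyl)oxy]methyl}phenoxy]-2-oxo-2H-pyran-3-carboxylate; 19 (S)-tert-butyl[(1-methoxy-5-methylhex-1-yn-3-yl)oxy]dimethylsilane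
Product: 21 benzyl 6-[2-(benzyloxy)-4-methyl-6-{[(triisopropylsilyl)oxy]methyl}phenoxy]-3-[(1S)-1-{[tert-butyl(dimethyl)silyl]oxy}-3-methylbutyl]-2-methoxybenzoate, via bicyclic lactone cycloadduct 20 (not isolated)
Conditions: 19 (2.5 equiv), toluene, 110 °C, sealed tube; xylene, 140 °C if slow
Reagents that add atoms: none
Why: Inverse-electron-demand [4+2] cycloaddition of a 2-pyrone with an alkyne followed by retro-[4+2] loss of CO2, the established pyrone-to-benzene annulation in the electron-poor diene/electron-rich two-carbon partner variant known for 3-alkoxycarbonyl-2-pyrones with ketene acetals and ynamines. The C3 ester and the lactone carbonyl lower the diene LUMO, whose largest coefficient is at C6, while the HOMO of the ynol ether is largest at the carbon beta to OMe, so the leading bond joins that chain-bearing carbon to pyrone C6 and the OMe-bearing carbon then closes on C3. This asynchronous closure forms the six-membered carbocycle of ring A across pyrone C3 and C6 and gives the bridged lactone 20. Expulsion of CO2 from 20 is irreversible and yields the arene with no oxidant. No stereocenter is created in the product, because the two bridgehead centres of 20 disappear on aromatisation. The silyloxy carbon is not a reacting centre and has no epimerisation pathway under neutral thermal conditions, so its (S) configuration is retained. The selectivity required is regiochemical (OMe between ester and side chain), and it is secured by the matched polarisation of the two strongly biased partners; the methyl ynol ether also lacks the beta-hydrogen needed for retro-ene fragmentation to a ketene, so it tolerates the heating.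

Step 15
Reactants: 21 benzyl 6-[2-(benzyloxy)-4-methyl-6-{[(triisopropylsilyl)oxy]methyl}phenoxy]-3-[(1S)-1-{[tert-butyl(dimethyl)silyl]oxy}-3-methylbutyl]-2-methoxybenzoate
Product: 22 3-[(1S)-1-{[tert-butyl(dimethyl)silyl]oxy}-3-methylbutyl]-6-[2-hydroxy-4-methyl-6-{[(triisopropylsilyl)oxy]methyl}phenoxy]-2-methoxybenzoic acid
Conditions: H2 (1 atm), 10% Pd/C, EtOAc, rt
Reagents that add atoms: none
Why: Hydrogenolysis of a benzyl ester and a benzyl aryl ether; both benzylic alcohols are still silyl ethers, which resist C–O hydrogenolysis in a neutral aprotic solvent, so the stereocenter is not touched.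

Step 16
Reactants: 22 3-[(1S)-1-{[tert-butyl(dimethyl)silyl]oxy}-3-methylbutyl]-6-[2-hydroxy-4-methyl-6-{[(triisopropylsilyl)oxy]methyl}phenoxy]-2-methoxybenzoic acid
Product: 23 6-[2-hydroxy-6-(hydroxymethyl)-4-methylphenoxy]-3-[(1S)-1-hydroxy-3-methylbutyl]-2-methoxybenzoic acid
Conditions: Bu4NF (5 equiv), THF, 0 °C to rt; dilute aq. HCl to pH 4
Reagents that add atoms: none
Why: Fluoride-induced cleavage of both silyl ethers, driven by Si–F bond formation; the carbinol carbon has no epimerisation pathway under these conditions and the brief, mildly acidic work-up does not ionise it.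

Compound list

1 | creosol (2-methoxy-4-methylphenol) | Cc1ccc(O)c(OC)c1 | starting material
2 | 2-hydroxy-3-methoxy-5-methylbenzaldehyde | COc1cc(C)cc(C=O)c1O | intermediate
3 | 2,3-dihydroxy-5-methylbenzaldehyde | Cc1cc(O)c(O)c(C=O)c1 | intermediate
4 | 3-(benzyloxy)-2-hydroxy-5-methylbenzaldehyde | Cc1cc(OCc2ccccc2)c(O)c(C=O)c1 | intermediate
5 | 2-(benzyloxy)-6-(hydroxymethyl)-4-methylphenol | Cc1cc(CO)c(O)c(OCc2ccccc2)c1 | intermediate
6 | 2-(benzyloxy)-4-methyl-6-{[(triisopropylsilyl)oxy]methyl}phenol | Cc1cc(CO[Si](C(C)C)(C(C)C)C(C)C)c(O)c(OCc2ccccc2)c1 | intermediate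
7 | dibenzyl malonate | O=C(CC(=O)OCc1ccccc1)OCc1ccccc1 | starting material
8 | (E)-3-ethoxyacryloyl chloride | CCO/C=C/C(Cl)=O | starting material
9 | dibenzyl 2-[(2E)-3-ethoxyprop-2-enoyl]propanedioate | CCO/C=C/C(=O)C(C(=O)OCc1ccccc1)C(=O)OCc1ccccc1 | intermediate
10 | benzyl 4-hydroxy-2-oxo-2H-pyran-3-carboxylate | O=C1OC=CC(O)=C1C(=O)OCc1ccccc1 | intermediate
11 | benzyl 4-chloro-2-oxo-2H-pyran-3-carboxylate | O=C1OC=CC(Cl)=C1C(=O)OCc1ccccc1 | intermediate
12 | benzyl 4-[2-(benzyloxy)-4-methyl-6-{[(triisopropylsilyl)oxy]methyl}phenoxy]-2-oxo-2H-pyran-3-carboxylate | O=C(OCc1ccccc1)C1=C(Oc2c(OCc3ccccc3)cc(C)cc2CO[Si](C(C)C)(C(C)C)C(C)C)C=COC1=O | intermediate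
13 | chloroacetaldehyde dimethyl acetal (2-chloro-1,1-dimethoxyethane) | COC(CCl)OC | starting material
14 | isovaleraldehyde (3-methylbutanal) | CC(C)CC=O | starting material
15 | lithium methoxyacetylide | [Li]C#COC | intermediate
16 | rac-1-methoxy-5-methylhex-1-yn-3-ol | COC#CC(O)CC(C)C | intermediate
17 | 1-methoxy-5-methylhex-1-yn-3-one | COC#CC(=O)CC(C)C | intermediate
18 | (S)-1-methoxy-5-methylhex-1-yn-3-ol | COC#C[C@@H](O)CC(C)C | intermediate
19 | (S)-tert-butyl[(1-methoxy-5-methylhex-1-yn-3-yl)oxy]dimethylsilane | COC#C[C@@H](O[Si](C)(C)C(C)(C)C)CC(C)C | intermediate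
20 | benzyl 5-[2-(benzyloxy)-4-methyl-6-{[(triisopropylsilyl)oxy]methyl}phenoxy]-7-[(1S)-1-{[tert-butyl(dimethyl)silyl]oxy}-3-methylbutyl]-8-methoxy-3-oxo-2-oxabicyclo[2.2.2]octa-5,7-diene-4-carboxylate (bridgehead configuration not defined, transient) | O=C1OC2C=C(Oc3c(OCc4ccccc4)cc(C)cc3CO[Si](C(C)C)(C(C)C)C(C)C)C1(C(=O)OCc1ccccc1)C(OC)=C2[C@@H](O[Si](C)(C)C(C)(C)C)CC(C)C | intermediate
21 | benzyl 6-[2-(benzyloxy)-4-methyl-6-{[(triisopropylsilyl)oxy]methyl}phenoxy]-3-[(1S)-1-{[tert-butyl(dimethyl)silyl]oxy}-3-methylbutyl]-2-methoxybenzoate | COc1c([C@@H](O[Si](C)(C)C(C)(C)C)CC(C)C)ccc(Oc2c(OCc3ccccc3)cc(C)cc2CO[Si](C(C)C)(C(C)C)C(C)C)c1C(=O)OCc1ccccc1 | intermediate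
22 | 3-[(1S)-1-{[tert-butyl(dimethyl)silyl]oxy}-3-methylbutyl]-6-[2-hydroxy-4-methyl-6-{[(triisopropylsilyl)oxy]methyl}phenoxy]-2-methoxybenzoic acid | COc1c([C@@H](O[Si](C)(C)C(C)(C)C)CC(C)C)ccc(Oc2c(O)cc(C)cc2CO[Si](C(C)C)(C(C)C)C(C)C)c1C(=O)O | intermediate
23 | 6-[2-hydroxy-6-(hydroxymethyl)-4-methylphenoxy]-3-[(1S)-1-hydroxy-3-methylbutyl]-2-methoxybenzoic acid | COc1c([C@@H](O)CC(C)C)ccc(Oc2c(O)cc(C)cc2CO)c1C(=O)O | target

Total step count: 16. Longest linear sequence: 9 steps (steps 1 to 5, 9, 14, 15 and 16, from creosol 1).

Least certain steps

Step 14 (key step). The 4-aryloxy group donates into the pyrone and raises its LUMO, so cycloaddition may be slow and thermal oligomerisation of the ynol ether may outpace it. The nucleophilic alkyne carbon may also attack C4 and displace the aryloxide instead of bonding at C6. Fallback: keep the same two ring bonds but change the two-carbon partner to its ketene acetal, the best-documented partner for 3-alkoxycarbonyl-2-pyrones. Setting out from 19, base-catalysed addition of methanol (NaOMe cat., MeOH, warm) should give (S)-tert-butyl[(1,1-dimethoxy-5-methylhex-1-en-3-yl)oxy]dimethylsilane F1. Heating F1 with 12 in toluene should give, after cycloaddition and loss of CO2, benzyl 2-[2-(benzyloxy)-4-methyl-6-{[(triisopropylsilyl)oxy]methyl}phenoxy]-5-[(1S)-1-{[tert-butyl(dimethyl)silyl]oxy}-3-methylbutyl]-6,6-dimethoxycyclohexa-1,3-diene-1-carboxylate F2. F2 loses methanol on continued heating and returns to the route at 21.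

Step 7. The lactonisation may lose out to retro-Claisen deacylation of the acylmalonate or to acid cleavage of both benzyl esters. Fallback: chlorinate before closing the ring. Setting out from 9, POCl3 and Bu3N should convert the enol into dibenzyl 2-[(2E)-1-chloro-3-ethoxyprop-2-en-1-ylidene]propanedioate F3. F3 is a 3-alkoxyallylidene malonate, the substrate type for which the formic acid closure to a 2-pyrone is established. The closure of F3 in HCO2H returns to the route at 11 and bypasses 10.

Step 12. The alkoxy-ynone is a vinylogous ester and may suffer conjugate addition of 2-propanol, or reduce slowly with eroded enantioselectivity. Fallback: resolve instead of reducing asymmetrically. Setting out from 16, acylation with (S)-2-acetoxypropanoyl chloride (pyridine, DMAP, CH2Cl2) should give the diastereomeric esters (3S)-1-methoxy-5-methylhex-1-yn-3-yl (2S)-2-acetoxypropanoate F4 and (3R)-1-methoxy-5-methylhex-1-yn-3-yl (2S)-2-acetoxypropanoate F5. These would be separated by chromatography, and methanolysis of F4 (K2CO3, MeOH, 0 °C) returns to the route at 18.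

Step 5. Competing silylation of the phenol may give mixtures of mono- and bis-silyl ethers. Fallback: silylate exhaustively and then unmask the phenol selectively. Setting out from 5, TIPSOTf and 2,6-lutidine should give [3-(benzyloxy)-5-methyl-2-{[tri(propan-2-yl)silyl]oxy}phenyl]methoxy-tri(propan-2-yl)silane F6. The aryl silyl ether of F6 is cleaved much faster than the alkyl one by one equivalent of Bu4NF at −20 °C, which returns to the route at 6.

Further compounds

F1 | step 14 | (S)-tert-butyl[(1,1-dimethoxy-5-methylhex-1-en-3-yl)oxy]dimethylsilane | COC(OC)=C[C@@H](O[Si](C)(C)C(C)(C)C)CC(C)C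
F2 | step 14 | benzyl 2-[2-(benzyloxy)-4-methyl-6-{[(triisopropylsilyl)oxy]methyl}phenoxy]-5-[(1S)-1-{[tert-butyl(dimethyl)silyl]oxy}-3-methylbutyl]-6,6-dimethoxycyclohexa-1,3-diene-1-carboxylate (ring CH configuration not defined, transient) | COC1(OC)C(C(=O)OCc2ccccc2)=C(Oc2c(OCc3ccccc3)cc(C)cc2CO[Si](C(C)C)(C(C)C)C(C)C)C=CC1[C@@H](O[Si](C)(C)C(C)(C)C)CC(C)C
F3 | step 7 | dibenzyl 2-[(2E)-1-chloro-3-ethoxyprop-2-en-1-ylidene]propanedioate | CCO/C=C/C(Cl)=C(C(=O)OCc1ccccc1)C(=O)OCc1ccccc1
F4 | step 12 | (3S)-1-methoxy-5-methylhex-1-yn-3-yl (2S)-2-acetoxypropanoate | COC#C[C@@H](OC(=O)[C@H](C)OC(C)=O)CC(C)C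
F5 | step 12 | (3R)-1-methoxy-5-methylhex-1-yn-3-yl (2S)-2-acetoxypropanoate | COC#C[C@H](OC(=O)[C@H](C)OC(C)=O)CC(C)C
F6 | step 5 | [3-(benzyloxy)-5-methyl-2-{[tri(propan-2-yl)silyl]oxy}phenyl]methoxy-tri(propan-2-yl)silane | Cc1cc(CO[Si](C(C)C)(C(C)C)C(C)C)c(O[Si](C(C)C)(C(C)C)C(C)C)c(OCc2ccccc2)c1
A1 | alternative 1 | 6-[6-(dimethoxymethyl)-2-hydroxy-4-methylphenoxy]-2-methoxy-3-[(1S)-3-methyl-1-{[tri(propan-2-yl)silyl]oxy}butyl]benzoic acid | COc1c([C@@H](O[Si](C(C)C)(C(C)C)C(C)C)CC(C)C)ccc(Oc2c(O)cc(C)cc2C(OC)OC)c1C(=O)O
A2 | alternative 1 | 2-methoxy-3-[(1S)-3-methyl-1-{[tri(propan-2-yl)silyl]oxy}butyl]-6-[(2-oxopent-3-yn-1-yl)oxy]benzoic acid | COc1c([C@@H](O[Si](C(C)C)(C(C)C)C(C)C)CC(C)C)ccc(OCC(=O)C#CC)c1C(=O)O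
A3 | alternative 1 | 1,1-dimethoxypropan-2-one | CC(=O)C(OC)OC
A4 | alternative 2 | methyl 6-[2-(benzyloxy)-4-methyl-6-{[(triisopropylsilyl)oxy]methyl}phenoxy]-2-hydroxy-3-[(1S)-3-methyl-1-{[tri(propan-2-yl)silyl]oxy}butyl]benzoate | COC(=O)c1c(O)c([C@@H](O[Si](C(C)C)(C(C)C)C(C)C)CC(C)C)ccc1Oc1c(OCc2ccccc2)cc(C)cc1CO[Si](C(C)C)(C(C)C)C(C)C
A5 | alternative 2 | [(1-methoxy-2-{(1S)-3-methyl-1-[(triisopropylsilyl)oxy]butyl}buta-1,3-dien-1-yl)oxy]trimethylsilane (enol geometry not defined) | COC(O[Si](C)(C)C)=C(C=C)[C@@H](O[Si](C(C)C)(C(C)C)C(C)C)CC(C)C
A6 | alternative 2 | methyl 3-[2-(benzyloxy)-4-methyl-6-{[(triisopropylsilyl)oxy]methyl}phenoxy]prop-2-ynoate | COC(=O)C#COc1c(OCc2ccccc2)cc(C)cc1CO[Si](C(C)C)(C(C)C)C(C)C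
A7 | alternative 3 | 6-[2-(benzyloxy)-4-methyl-6-{[(triisopropylsilyl)oxy]methyl}phenoxy]-2-methoxy-3-[(1S)-3-methyl-1-{[tri(propan-2-yl)silyl]oxy}butyl]benzoic acid | COc1c([C@@H](O[Si](C(C)C)(C(C)C)C(C)C)CC(C)C)ccc(Oc2c(OCc3ccccc3)cc(C)cc2CO[Si](C(C)C)(C(C)C)C(C)C)c1C(=O)O
A8 | alternative 3 | 3-methoxy-4-[(1S)-3-methyl-1-{[tri(propan-2-yl)silyl]oxy}butyl]-2-(trimethylsilyl)phenyl trifluoromethanesulfonate | COc1c([C@@H](O[Si](C(C)C)(C(C)C)C(C)C)CC(C)C)ccc(OS(=O)(=O)C(F)(F)F)c1[Si](C)(C)C
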